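The runs were generated by integration with made-up constants, noise included.

**The count.** If catalyst is dear, I ask two things of a flask: how many turnovers it needs, and how many its catalyst can make in the time given.

| flask | substrate | coupling partner | free catalyst | remark | time |
|---|---|---|---|---|---|
| west | 2.2 mM | 2.6 mM | 100 µM | run made earlier |  |
| delta | 8.0 mM | 10.0 mM | 100 µM |  | 15 min |
| alpha | 2.0 mM | 2.60 mM | 100 µM |  | 15 min |
| theta | 2.0 mM | 2.00 mM | 50 µM |  | 15 min |
| beta | 2.0 mM | 2.60 mM | 50 µM |  | 15 min |
| gamma | 6.0 mM | 1.20 mM | 25 µM |  | 15 min |
| epsilon | 2.0 mM | 2.00 mM | 150 µM |  | 15 min |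

west run (percent of the substrate charged)

| time / min | target / % | substrate / % |
|---|---|---|
| 0.250 | 2.2 | 94.1 |
| 0.417 | 5.0 | 92.7 |
| 0.833 | 9.5 | 88.6 |
| 1.50 | 15.8 | 81.6 |
| 3.00 | 26.2 | 72.3 |

(readings scatter by 1 percentage point)

- candidate steps: substrate + free catalyst <-> catalyst intermediate A; coupling partner + catalyst intermediate A <-> catalyst intermediate B; catalyst intermediate B <-> free catalyst + target
- no earlier run changes the charge of free catalyst; that part of a forecast is a guess

1. the flasks by amount of target, in percent of the substrate charged, highest first, at 15 min (delta / alpha / theta / beta / gamma / epsilon)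
2. the amount of target, in percent of the substrate charged of the flask you put first, at 15 min
3. the amount of target, in percent of the substrate charged of the flask you put last, at 15 min

**West rate.** West held target at 26.2 % of its substrate charge at 3.00 min, which read as 1.92 min⁻¹. That is the turnover rate, a mean read over that run: target formed per catalyst charged per minute. Held for 15 min, it came to 28.8 turnovers. To finish, a flask needs its substrate charge over its catalyst charge.

**Catalyst.** No earlier run had changed the catalyst charge, so I guessed that the rate per catalyst held. Alpha needed 20.0 turnovers, fewer than the 28.8 of the count, so by hand it would finish. Beta needed 40.0, so by hand it would reach 72.1 %.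

**Time.** My count grows with the time allowed, but the rate read in west fell from 2.32 min⁻¹ up to 1.50 min to 1.53 min⁻¹ after it. I therefore took my budget as a high one.

**Two charges.** Delta needed 80.0 turnovers. With the rate scaled to its partner charge, the budget was 111, more than that, so by hand delta would finish. In gamma the product of the two charges was 1.26 times that of west, so I carried the rate unscaled. That gave 12.0 % of the substrate, less than the 20.0 % that its coupling partner, the limiting reagent, allowed.

**The forecast.** The forecast gave delta > alpha > epsilon > beta > theta > gamma, with delta at 80 % (62 % to 93 %) and gamma at 10 % (6.5 % to 13.5 %). Its ground for gamma began: “Gamma is capped at 20% by its partner”. Its gamma stood lower than mine.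

**The result.** The flasks came out as delta > alpha > beta > epsilon > theta > gamma, with delta at 68.8 % and gamma at 8.33 %.

    substrate + free catalyst ⇌ catalyst intermediate A (K = 450 M⁻¹, k = 7000 M⁻¹ s⁻¹)
    coupling partner + catalyst intermediate A ⇌ catalyst intermediate B (K = 42.0 M⁻¹, k = 39.0 M⁻¹ s⁻¹)
    catalyst intermediate B ⇌ free catalyst + target (K = 0.0270 M, k = 35.0 s⁻¹)

**Gamma counted.** Gamma's 8.33 % was 20.0 turnovers in 15 min, a mean rate of 1.33 min⁻¹, lower than the west rate of 1.92 min⁻¹. The neighbouring flask was gamma read at 6.0 min. The west rate gave it 11.5 turnovers, or 4.80 % of the substrate. The flask gave 4.21 %, which is 10.1 turnovers, at a mean rate of 1.68 min⁻¹.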